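The readings are simulated with made-up constants; the scatter is artificial.

A unit of substrate cannot end as both product and something else, so count the fraction left over, not the fraction made.

| flask | substrate | reagent | remark | time |
|---|---|---|---|---|
| epsilon | 0.042 M | 2 equiv | run made earlier |  |
| theta | 0.17 M | 2 equiv | run made earlier |  |
| flask | 0.083 M | 2.00 equiv |  | 15 d |

- epsilon (time / d: substrate / %, product / %, intermediate C / %): 1.04: 0, 48.3, 17.0; 1.67: 1.0, 52.9, 28.8; 2.50: 1.4, 51.7, 32.0; 4.00: 0, 53.5, 34.7; 8.00: 1.8, 52.5, 36.4; 12.0: 0, 52.5, 35.5
- theta (time / d: substrate / %, product / %, intermediate C / %): 0.833: 1.8, 19.0, 30.6; 2.50: 0, 20.9, 51.2; 4.00: 1.6, 19.0, 59.0; 6.00: 0, 22.1, 61.1; 10.0: 0.2, 21.2, 63.1; 12.0: 0, 21.0, 62.5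

(each reading ± 1 percentage point)

- the reaction counts as stopped when no species that holds the substrate changes by six tenths of a point or more over the second half of the time

1. why nothing more happens at 15 d, or that something still does (forward and back rates have come level / it is still moving / the reagent has run out first / all of the substrate has reacted)
2. share of the substrate used up at 15 d
3. product at 15 d, in percent of the substrate charged
4. intermediate C at 15 d, in percent of the substrate charged

Both runs lose their substrate early: it reads 0% at 1.04 d in the epsilon run and 1.8% at 0.833 d in the theta run, against a scatter of 1 percentage point. Product then stands still within a few points; the epsilon run reads 52.9% at 1.67 d and 52.5% at 12.0 d. So take Z, the last product reading, and L, the fraction left, meaning the substrate that did not become product. With c the starting substrate concentration, define the balance concentration q = cZ/L, the c at which the product route keeps level with the rest.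

epsilon: q = 0.042 M × 52.5% / 47.5% = 0.0464 M

theta: q = 0.17 M × 21.0% / 79.0% = 0.0452 M

Take the mean, 0.0458 M, as q. The value holds across a factor of 4.05 in c, so you read a route that needs no reagent racing one whose rate grows with c at fixed equivalents. This flask's c is twice the epsilon run's, so you take Z/L lower than in that run by the same factor.

Z/L = q/c = 0.552, so L = 64.4% and Z = 35.6%

You expect no substrate at 15 d, since the epsilon run reads 0% at 1.04 d, an earlier time, so your answer for the end is that the substrate has reacted.

The forecast gave 100% conversion, 36% product and 50% intermediate C, and for the end forward and back rates have come level, from “a reversible step at equilibrium”.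

The flask gives 100% conversion, 35.6% product, 50.1% intermediate C, and for the end all of the substrate has reacted.

    substrate + reagent → intermediate A (k = 7.80 L mol⁻¹ h⁻¹)
    substrate → intermediate B (k = 0.720 h⁻¹)
    intermediate B → product (k = 0.0850 h⁻¹)
    intermediate A ⇌ intermediate C (K = 3.50, k = 0.0240 h⁻¹)
    reagent + intermediate B ⇌ intermediate D (K = 74.0 L mol⁻¹, k = 0.140 L mol⁻¹ h⁻¹)
    intermediate D → intermediate C (k = 0.350 h⁻¹)
    reagent ⇌ dormant form (K = 0.170, k = 0.180 h⁻¹)

In this flask substrate stands at 0% by 1.50 d, and at the end 0% of it remains against 58% of the reagent's own charge, unbound, so substrate is the limiting reagent. Between 1.50 d and 7.50 d, with substrate at 0%, product went from 34.5% to 35.6% and intermediate C from 35.3% to 49.9%. The flask's own q is 0.0458 M.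

With 0.033 M of substrate and the same equivalents, q gives Z/L = 1.39, so product 58.1%. The computed flask holds 58.3%.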